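The benzene ring is disconnected at C1–C2 and C5–C6. A thermal [4+2] addition of a 1,1,3-trioxygenated penta-1,3-diene to an alk-2-ynoate, followed by loss of methanol, makes both bonds and the arene in one operation: ring carbons C1 (carboxyl) and C6 (13-methyltetradecyl) are the alpha and beta carbons of the ynoate, and C2–C5 (OH, H, OH, CH3) are C1–C4 of methyl 3-oxopentanoate with their oxygens in place. The precursors are the (3Z)-bis(trimethylsilyl) dienol ether of that keto ester and benzyl 16-methylheptadec-2-ynoate; the benzyl ester is chosen so that the acid is released by neutral hydrogenolysis and not by hydrolysis of a doubly ortho-flanked salicylate.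

Key step: step 7

Assumption: the geometry of the ketene acetal bond C1=C2 in 13 and 14 (drawn with OCH3 cis to C3) and of the enol ether bond in 12 (drawn E) is not controlled and has no consequence, because these carbons become the ketal carbon of 15 and then aromatic carbons; 15 is drawn with the relative configuration that follows from 14 as shown.

Step 1
Reactants: 1 12-bromododecan-1-ol; 2 isopropylmagnesium bromide
Product: 5 13-methyltetradecan-1-ol, via bromomagnesium 12-bromododecan-1-olate 3 (not isolated), via bromomagnesium 13-methyltetradecan-1-olate 4 (not isolated)
Conditions: i-PrMgBr (3 equiv), Li2CuCl4 (3 mol%), THF, −78 °C to rt; then 1 M HCl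
Reagents that add atoms: none
Why: Copper-catalysed Grignard cross-coupling of Kochi type: one equivalent of the Grignard reagent is spent on the hydroxyl, and the organocopper species formed from Li2CuCl4 should then displace the unhindered primary bromide, as is routine for ω-bromo alkanols.

Step 2
Reactants: 5 13-methyltetradecan-1-ol
Product: 6 1-bromo-13-methyltetradecane
Conditions: CBr4, PPh3, CH2Cl2, 0 °C to rt
Reagents that add atoms: carbon tetrabromide, BrC(Br)(Br)Br
Why: Appel reaction: the alkoxyphosphonium ion generated from PPh3 and CBr4 should be displaced by bromide in an SN2 step at the primary carbon, and the saturated chain offers no competing site.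

Step 3
Reactants: 6 1-bromo-13-methyltetradecane; 7 lithium acetylide–ethylenediamine complex (LiC≡CH·H2NCH2CH2NH2)
Product: 8 15-methylhexadec-1-yne
Conditions: LiC≡CH·H2NCH2CH2NH2 (1.5 equiv), DMSO/THF, 0 °C to rt
Reagents that add atoms: none
Why: SN2 alkylation of an acetylide by a primary alkyl bromide in a dipolar aprotic medium, which should deliver the terminal alkyne in one operation because the monolithiated acetylene complex alkylates only once.

Step 4
Reactants: 8 15-methylhexadec-1-yne
Product: 10 benzyl 16-methylheptadec-2-ynoate, via lithium 15-methylhexadec-1-yn-1-ide 9 (not isolated)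
Conditions: n-BuLi, THF, −78 to 0 °C; then cannulated into ClCO2Bn (1.5 equiv), THF, −78 °C
Reagents that add atoms: benzyl chloroformate, O=C(Cl)OCc1ccccc1
Why: Deprotonation of the terminal alkyne and C-acylation of the lithium acetylide by a chloroformate (alkoxycarbonylation); adding the acetylide to excess chloroformate at −78 °C should keep it from attacking the ynoate that is being formed.

Step 5
Reactants: 11 methyl 3-oxopentanoate
Product: 12 methyl (E)-3-(trimethylsilyloxy)pent-2-enoate (may contain the Z isomer)
Conditions: Me3SiCl, Et3N, hexane, rt; filtration, distillation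
Reagents that add atoms: chlorotrimethylsilane, C[Si](C)(C)Cl
Why: Silyl enol ether formation from the enolisable beta-keto ester under Me3SiCl/Et3N, the first stage of the standard two-stage preparation of 1-alkoxy-1,3-bis(silyloxy)dienes; both geometric isomers should converge on the same dienolate in step 6.

Step 6
Reactants: 12 methyl (E)-3-(trimethylsilyloxy)pent-2-enoate
Product: 14 (1E,3Z)-1-methoxy-1,3-bis(trimethylsilyloxy)penta-1,3-diene, via lithium dienolate 13 (not isolated)
Conditions: LiN(i-Pr)2 (commercial solution), THF, −78 °C; Me3SiCl, −78 °C to rt; hexane, filtration under argon, used crude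
Reagents that add atoms: chlorotrimethylsilane, C[Si](C)(C)Cl
Why: Kinetic gamma-deprotonation by LiN(i-Pr)2 gives the extended ester dienolate and the hard silyl chloride should trap it on oxygen as the silyl ketene acetal, while allylic strain against the ester in the E enoate turns the terminal methyl away from C2 and so should favour the 3Z geometry.

Step 7
Reactants: 14 (1E,3Z)-1-methoxy-1,3-bis(trimethylsilyloxy)penta-1,3-diene; 10 benzyl 16-methylheptadec-2-ynoate
Product: 17 benzyl 2,4-dihydroxy-5-methyl-6-(13-methyltetradecyl)benzoate, via cyclohexa-1,4-diene cycloadduct 15 (not isolated), via bis(trimethylsilyl) aryl ether 16 (not isolated)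
Conditions: 14 (3 equiv, in portions), neat, 140 °C, sealed tube, argon; then 1 M HCl, THF, rt
Reagents that add atoms: none
Why: This is a normal-electron-demand Diels–Alder reaction of a 1-alkoxy-1,3-bis(silyloxy)diene with an acetylenic ester, a known route to 2,4-dihydroxybenzoates: the HOMO of 14 has its largest terminal coefficient at the CH3CH= carbon and the LUMO of 10 at the alkyne carbon beta to the ester, so a concerted but asynchronous transition state should form C5–C6 ahead of C1–C2 (arene numbering). The six-membered carbocycle is closed by this intermolecular [4+2] union of a four-carbon and a two-carbon unit, both sigma bonds being made suprafacially on the s-cis diene; should the process turn stepwise, the second bond would form by 6-exo-trig attack of the allenoate carbon on the silyloxycarbenium centre and lead to the same ring. Cycloadduct 15 carries a mixed methyl silyl ketal at the carbon that becomes C2 and a hydrogen at the carbon that becomes C5, so 1,4-elimination of methanol should aromatise it to 16 without an oxidant, and dilute acid then removes both silyl groups. No stereocentre survives, since the two sp3 centres of 15 are erased on aromatisation. The selectivity that matters is regiochemical, the ester ending next to the former ketene acetal carbon, and it is secured by the donor pattern of the diene (all three oxygens reinforce the nucleophilicity of the methyl-bearing terminus), while the 3Z geometry holds that methyl on the outer side of the s-cis diene where it does not block the approach. Because a methyl-substituted terminus and a beta-alkyl ynoate make a slow pairing, the diene is used in excess and added in portions without solvent.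

Step 8
Reactants: 17 benzyl 2,4-dihydroxy-5-methyl-6-(13-methyltetradecyl)benzoate
Product: 18 2,4-dihydroxy-5-methyl-6-(13-methyltetradecyl)benzoic acid
Conditions: H2 (1 atm), 10% Pd/C, EtOAc, rt; filtration, concentration below 30 °C
Reagents that add atoms: none
Why: Heterogeneous palladium-catalysed hydrogenolysis of the benzylic C–O bond of a benzyl ester should free the acid at room temperature under neutral conditions, where the saturated chain, the phenols and the arene are inert and the absence of base and heat keeps the 2,4-dihydroxybenzoic acid from decarboxylating.

Compound list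
1 | 12-bromododecan-1-ol | OCCCCCCCCCCCCBr | starting material
2 | isopropylmagnesium bromide | CC(C)[Mg]Br | starting material
3 | bromomagnesium 12-bromododecan-1-olate (formed in the flask) | Br[Mg]OCCCCCCCCCCCCBr | intermediate
4 | bromomagnesium 13-methyltetradecan-1-olate (formed in the flask) | CC(C)CCCCCCCCCCCCO[Mg]Br | intermediate
5 | 13-methyltetradecan-1-ol | CC(C)CCCCCCCCCCCCO | intermediate
6 | 1-bromo-13-methyltetradecane | CC(C)CCCCCCCCCCCCBr | intermediate
7 | lithium acetylide–ethylenediamine complex | [Li]C#C.NCCN | starting material
8 | 15-methylhexadec-1-yne | C#CCCCCCCCCCCCCC(C)C | intermediate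
9 | lithium 15-methylhexadec-1-yn-1-ide (formed in the flask) | [Li]C#CCCCCCCCCCCCCC(C)C | intermediate
10 | benzyl 16-methylheptadec-2-ynoate | O=C(OCc1ccccc1)C#CCCCCCCCCCCCCC(C)C | intermediate
11 | methyl 3-oxopentanoate | CCC(=O)CC(=O)OC | starting material
12 | methyl (E)-3-(trimethylsilyloxy)pent-2-enoate (may contain the Z isomer) | CC/C(O[Si](C)(C)C)=C\C(=O)OC | intermediate
13 | lithium (1Z,3Z)-1-methoxy-3-(trimethylsilyloxy)penta-1,3-dien-1-olate (lithium dienolate, formed in the flask; same spatial arrangement as 14) | C/C=C(O[Si](C)(C)C)/C=C(\OC)O[Li] | intermediate
14 | (1E,3Z)-1-methoxy-1,3-bis(trimethylsilyloxy)penta-1,3-diene | C/C=C(O[Si](C)(C)C)/C=C(\OC)O[Si](C)(C)C | intermediate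
15 | benzyl 6-methoxy-3-methyl-2-(13-methyltetradecyl)-4,6-bis(trimethylsilyloxy)cyclohexa-1,4-diene-1-carboxylate (racemic, 3-methyl cis to 6-silyloxy; formed in the flask) | CO[C@]1(O[Si](C)(C)C)C=C(O[Si](C)(C)C)[C@@H](C)C(CCCCCCCCCCCCC(C)C)=C1C(=O)OCc1ccccc1 | intermediate
16 | benzyl 5-methyl-6-(13-methyltetradecyl)-2,4-bis(trimethylsilyloxy)benzoate (formed in the flask) | Cc1c(O[Si](C)(C)C)cc(O[Si](C)(C)C)c(C(=O)OCc2ccccc2)c1CCCCCCCCCCCCC(C)C | intermediate
17 | benzyl 2,4-dihydroxy-5-methyl-6-(13-methyltetradecyl)benzoate | Cc1c(O)cc(O)c(C(=O)OCc2ccccc2)c1CCCCCCCCCCCCC(C)C | intermediate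
18 | 2,4-dihydroxy-5-methyl-6-(13-methyltetradecyl)benzoic acid | Cc1c(O)cc(O)c(C(=O)O)c1CCCCCCCCCCCCC(C)C | target

Total step count: 8. Longest linear sequence: 6 steps (steps 1, 2, 3, 4, 7 and 8); the diene arm (steps 5 and 6) joins at step 7.

Steps most likely to fail

Step 7. At the temperature this hindered pairing needs, the bis-silyl diene may degrade faster than it adds, through silyl migration from oxygen to carbon, hydrolysis by trace moisture or self-condensation. Any 3E diene also cannot reach a productive s-cis geometry, so the ynoate would be recovered or consumed by conjugate addition without ring closure. The fallback keeps the same two ring bonds but replaces the alkyne by its allene isomer, a more reactive and less congested dienophile; it sets out from bromide 6 and returns to the route at 17. Bromide 6 is converted with Mg in THF into 13-methyltetradecylmagnesium bromide F1, which is carboxylated with CO2 and acidified with dilute HCl to 14-methylpentadecanoic acid F2. Oxalyl chloride with catalytic DMF in CH2Cl2 gives 14-methylpentadecanoyl chloride F3. Et3N dehydrochlorinates F3 to the ketene 15-methylhexadec-1-en-1-one F4, which is trapped in the same flask by Ph3P=CHCO2Bn (Wittig olefination of a ketene) to give racemic benzyl 16-methylheptadeca-2,3-dienoate F5. Heating F5 with diene 14 in toluene at 80–110 °C should give, by Diels–Alder addition across the conjugated allene double bond, benzyl 2-methoxy-5-methyl-6-(13-methyltetradecylidene)-2,4-bis(trimethylsilyloxy)cyclohex-3-ene-1-carboxylate F6. F6 loses methanol and shifts its exocyclic double bond into the ring to give 16, and the acidic work-up of step 7 then delivers 17.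

Step 1. The secondary alkylcopper intermediate may isomerise to a linear propyl group by beta-hydride elimination and re-addition, or the poorly soluble bromomagnesium alkoxide may stall the coupling; either would leave a chain mixture that cannot be separated later. The fallback builds the iso terminus by olefination and hydrogenation; it sets out from 1 and returns at 5. Compound 1 is heated with PPh3 in MeCN to give (12-hydroxydodecyl)triphenylphosphonium bromide F7. NaN(SiMe3)2 (2.2 equiv) in THF converts F7 into the alkoxide ylide sodium 12-(triphenylphosphoranylidene)dodecan-1-olate F8, which reacts with acetone in a Wittig olefination to give, after dilute HCl work-up, 13-methyltetradec-12-en-1-ol F9. Hydrogenation of F9 (H2, Pd/C, EtOAc) gives 5.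

Step 3. The strongly basic acetylide medium may eliminate HBr from the bromide instead of substituting it, or may move the triple bond away from the chain end, and the long-chain bromide may dissolve poorly in DMSO. The fallback uses a silyl-capped acetylide in an ethereal medium, which can neither isomerise nor alkylate twice; it sets out from 6 and returns at 8. Bromide 6 alkylates lithium (trimethylsilyl)acetylide, made from ethynyltrimethylsilane and n-BuLi in THF/DMPU at −78 °C to rt, to give trimethyl(15-methylhexadec-1-yn-1-yl)silane F10. K2CO3 in MeOH then removes the silyl group and gives 8.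

Further compounds
F1 | step 7 | 13-methyltetradecylmagnesium bromide (formed in the flask) | CC(C)CCCCCCCCCCCC[Mg]Br
F2 | step 7 | 14-methylpentadecanoic acid | CC(C)CCCCCCCCCCCCC(=O)O
F3 | step 7 | 14-methylpentadecanoyl chloride | CC(C)CCCCCCCCCCCCC(=O)Cl
F4 | step 7 | 15-methylhexadec-1-en-1-one (ketene, formed in the flask) | CC(C)CCCCCCCCCCCC=C=O
F5 | step 7 | benzyl 16-methylheptadeca-2,3-dienoate (racemic) | O=C(OCc1ccccc1)C=C=CCCCCCCCCCCCC(C)C
F6 | step 7 | benzyl 2-methoxy-5-methyl-6-(13-methyltetradecylidene)-2,4-bis(trimethylsilyloxy)cyclohex-3-ene-1-carboxylate (stereoisomer mixture, formed in the flask) | COC1(O[Si](C)(C)C)C=C(O[Si](C)(C)C)C(C)C(=CCCCCCCCCCCCC(C)C)C1C(=O)OCc1ccccc1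
F7 | step 1 | (12-hydroxydodecyl)triphenylphosphonium bromide | OCCCCCCCCCCCC[P+](c1ccccc1)(c1ccccc1)c1ccccc1.[Br-]
F8 | step 1 | sodium 12-(triphenylphosphoranylidene)dodecan-1-olate (formed in the flask) | [Na]OCCCCCCCCCCCC=P(c1ccccc1)(c1ccccc1)c1ccccc1
F9 | step 1 | 13-methyltetradec-12-en-1-ol | CC(C)=CCCCCCCCCCCCO
F10 | step 3 | trimethyl(15-methylhexadec-1-yn-1-yl)silane | C[Si](C)(C)C#CCCCCCCCCCCCCC(C)C
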